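**Reading time.** Gamma is read at 88 min, the time of epsilon's last reading, and it holds epsilon's Q charge.

| flask | Q | E | Z | time |
|---|---|---|---|---|
| theta | 0.300 M | 6.00 × 10⁻⁴ M |  |  |
| eta | 0.450 M | 6.00 × 10⁻⁴ M |  |  |
| epsilon | 0.300 M | 3.00 × 10⁻⁴ M |  |  |
| alpha | 0.300 M | 6.00 × 10⁻⁴ M | 0.150 M |  |
| gamma | 0.300 M | 1.30 × 10⁻⁴ M |  | 88 min |

- theta run (time / min: [Z] / M): 3.2: 0.0082; 9.6: 0.0272; 18: 0.0466; 29: 0.0698; 41: 0.0887; 56: 0.1062; 71: 0.1187; 88: 0.1242
- eta run (time / min: [Z] / M): 3.2: 0.0122; 9.6: 0.0347; 18: 0.0616; 29: 0.0900; 41: 0.1157; 56: 0.1416; 71: 0.1583; 88: 0.1678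
- epsilon run (time / min: [Z] / M): 3.2: 0.0069; 9.6: 0.0164; 18: 0.0279; 29: 0.0433; 41: 0.0545; 56: 0.0659; 71: 0.0734; 88: 0.0823
- alpha run (time / min: [Z] / M): 3.2: 0.1545; 9.6: 0.1629; 18: 0.1715; 29: 0.1805; 41: 0.1861; 56: 0.1892; 71: 0.1892; 88: 0.1816

(standard deviation of a reading: 9 × 10⁻⁴ M)

1. reaction order in [E] at the outset, round the charge of the theta run, defined at two percent of the Q turned into Z
2. reaction order in [Q] at the outset, round the charge of the theta run, defined at two percent of the Q turned into Z (one fixed amount of Z, the same in the runs compared)
3. Z in the gamma run at 88 min, as a share of the Q charged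

- Overall: Q -> Z, with E as catalyst.
- Constant volume, constant temperature.
- The analysis sees a species whether free or bound.
- An order is taken over about fifteen percent of the charge, up and down.

**What matters.** Gamma holds 0.433 of epsilon's E charge. So I start from epsilon's last reading and look for one factor. The order in Q and the slowing over time act on both flasks, so as an approximation I take them to drop out of that factor. The step is rough: theta's last reading is higher than epsilon's, so the two have not used the same share of Q. One standard deviation of scatter is 1.09% of the last epsilon reading. The number to know well is the ratio of theta to epsilon. Their last readings give 1.51, and that ratio leads to 16.1% in gamma.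

**The number.** Summed over their readings, theta over epsilon is 1.59, for 2.00 times the E. I picture E working singly and resting partly in pairs, an off-cycle reservoir, with c_E in pairs growing as the square of single c_E. In that picture the ratio reads as the E held in pairs per working E in epsilon, 0.770, a reading taken from scattered sums over the whole run. In the same picture, dilution to gamma's charge opens pairs, so the factor is 0.541, not 0.433. My reckoning puts Z in gamma at 14.9% of the Q charged.

**The forecast.** It gave 0.7 (0.5 to 0.9) for Q, 0.68 (0.55 to 0.82) for E and 15% (12.5% to 18%) for gamma, with E pictured as “an inactive dimer in equilibrium with active monomer”.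

**The result.** The orders at the outset, round theta's charge, are 0.81 in E and 0.62 in Q, and gamma gives 14.4%. That is 0.526 of epsilon's last reading, beside the factor 0.541 built from 0.770.

    2 E ⇌ E2, settled at all times (398.0 M⁻¹)
    E + Q → Z + E (74.40 M⁻¹ min⁻¹)
    Z → Vy (0.01074 min⁻¹)
    2 Q ⇌ Q2, settled at all times (11.70 M⁻¹)

**One reason.** Q joining into Q2 holds down the Z in gamma. The simulated gamma run without that joining gives 32.9% against 14.4%. The same joining holds the order in Q at 0.62, where the simulated run without it gives 1.0.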